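**Retrosynthetic overview**
- C2–H: the (2S) centre is set last, by an enantioselective 1,4-hydride addition that dearomatises the benzo-γ-pyrone (ring C) of a 6-geranylflavone.
- O1–C2 and C3–C(aroyl): the flavone comes from a 1,3-diketone. This is made by C-acylation of the lithium polyanion of 3-geranylphloroacetophenone with O-silylated isovanilloyl chloride, and it closes through the OH para to geranyl.
- Ring A–geranyl bond: one C-geranylation of mirror-symmetric phloroacetophenone, in which C3 and C5 are equivalent.
- Ring order: rings A and B are bought as arenes. Ring C is the only ring built (step 3), and it is then dearomatised (step 4).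

Assumption: geranyl means (2E)-3,7-dimethylocta-2,6-dien-1-yl throughout, and (S)-DTBM-SEGPHOS is assigned to the (2S) product by analogy with 3-substituted cyclic enones; the (R)-ligand is equally available if the sense proves opposite.

**Step 1**
Reactants: 1 2,4,6-trihydroxyacetophenone (dried); 2 geranyl bromide
Product: 3 3-geranyl-2,4,6-trihydroxyacetophenone
Conditions: K2CO3 (1.0 equiv), acetone, reflux, 6 h
Reagents that add atoms: none
Why: Phenoxide C-alkylation (SN2) of the phloroglucinol-type ambident anion, whose ring carbons react like the central carbon of a β-triketone enolate, puts one geranyl group on C3, which is equivalent to C5 in mirror-symmetric 1 so that only one mono-C-alkyl isomer can form, and direct displacement at the primary allylic bromide keeps the E alkene; no stereocentre is created.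

**Step 2**
Reactants: 4 isovanillic acid (3-hydroxy-4-methoxybenzoic acid)
Product: 6 3-(tert-butyldimethylsilyloxy)-4-methoxybenzoyl chloride, via bis-silylated isovanillic acid 5 (not isolated)
Conditions: TBSCl (2.1 equiv), imidazole (2.1 equiv), CH2Cl2, rt, filter; then (COCl)2 (1.2 equiv), DMF (cat.), 0 °C to rt, evaporate
Reagents that add atoms: tert-butyldimethylsilyl chloride, CC(C)(C)[Si](C)(C)Cl; oxalyl chloride, O=C(Cl)C(=O)Cl
Why: Silylation of the phenol and the acid, followed by the neutral silyl ester to acid chloride exchange with the chloroiminium salt from oxalyl chloride and DMF, gives the acid chloride without free HCl, so the aryl silyl ether stays in place; no stereocentre is created.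

**Step 3**
Reactants: 3 3-geranyl-2,4,6-trihydroxyacetophenone; 6 3-(tert-butyldimethylsilyloxy)-4-methoxybenzoyl chloride
Product: 8 2-[3-(tert-butyldimethylsilyloxy)-4-methoxyphenyl]-6-geranyl-5,7-dihydroxy-4H-chromen-4-one, via 1,3-diketone 7 (not isolated)
Conditions: LiN(SiMe3)2 (5.0 equiv), THF, −78 to −10 °C; 6 (1.0 equiv), −78 °C to rt; then AcOH (excess), strip THF, AcOH, 100 °C, 3 h
Reagents that add atoms: none
Why: Claisen-type C-acylation of a lithium polyanion (three phenoxides plus the ketone enolate, the fifth equivalent of base taking the acidic diketone proton) occurs at the enolate carbon as the most basic site, and in acetate-buffered AcOH diketone 7 cyclodehydrates (Baker–Venkataraman-type flavone closure) mainly through the unhindered 6-OH para to geranyl, because the 2-OH is held in the chelate with the aryl ketone by the buttressing geranyl group and the 6-alkyl flavone is also the more stable isomer (about 3:1 expected, the minor 8-geranyl isomer being removed by chromatography at this achiral stage), while the weak buffered acid does not protonate the geranyl alkenes; no stereocentre is created.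

**Step 4 (key step)**
Reactants: 8 2-[3-(tert-butyldimethylsilyloxy)-4-methoxyphenyl]-6-geranyl-5,7-dihydroxy-4H-chromen-4-one
Product: 10 (2S)-6-geranyl-5,7-dihydroxy-2-(3-hydroxy-4-methoxyphenyl)chroman-4-one (target CNP0264411.1), via silylated 2H-chromene enol ether 9 (not isolated)
Conditions: Cu(OAc)2 (5 mol%), (S)-DTBM-SEGPHOS (5.5 mol%), (EtO)2MeSiH (8 equiv), toluene, 0 to 25 °C, 24 h; then Et3N·3HF (3 equiv), THF, 0 °C to rt
Reagents that add atoms: none
Why: Proposed new method: the ligated monovalent copper hydride first turns both acidic phenols into silyl ethers (protonolysis of Cu–H, then Cu–O/Si–H metathesis with loss of H2), then delivers hydride 1,4 to the Re face of C2 inside the chiral pocket of (S)-DTBM-SEGPHOS, which destroys the planar 10π benzo-γ-pyrone ring and sets (2S), the copper enolate being trapped at once as silyl enol ether 9 so that neither E1cB ring opening nor 1,2-reduction follows, the unactivated trisubstituted geranyl alkenes being inert to copper hydride and the mildly acidic fluoride work-up removing all four silyl groups without racemisation; the closest known reaction type is the copper hydride catalysed asymmetric conjugate reduction of 2-substituted chromones, thiochromones and β,β-disubstituted cyclic enones with hydrosilanes.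

**Compound list**
1 | 2,4,6-trihydroxyacetophenone (phloroacetophenone) | CC(=O)c1c(O)cc(O)cc1O | starting material
2 | geranyl bromide, (2E)-1-bromo-3,7-dimethylocta-2,6-diene | CC(C)=CCC/C(C)=C/CBr | starting material
3 | 3-geranyl-2,4,6-trihydroxyacetophenone | CC(=O)c1c(O)cc(O)c(C/C=C(\C)CCC=C(C)C)c1O | intermediate
4 | isovanillic acid | COc1ccc(C(=O)O)cc1O | starting material
5 | tert-butyldimethylsilyl 3-(tert-butyldimethylsilyloxy)-4-methoxybenzoate | COc1ccc(C(=O)O[Si](C)(C)C(C)(C)C)cc1O[Si](C)(C)C(C)(C)C | intermediate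
6 | 3-(tert-butyldimethylsilyloxy)-4-methoxybenzoyl chloride | COc1ccc(C(=O)Cl)cc1O[Si](C)(C)C(C)(C)C | intermediate
7 | 1-(3-geranyl-2,4,6-trihydroxyphenyl)-3-[3-(tert-butyldimethylsilyloxy)-4-methoxyphenyl]propane-1,3-dione | COc1ccc(C(=O)CC(=O)c2c(O)cc(O)c(C/C=C(\C)CCC=C(C)C)c2O)cc1O[Si](C)(C)C(C)(C)C | intermediate
8 | 2-[3-(tert-butyldimethylsilyloxy)-4-methoxyphenyl]-6-geranyl-5,7-dihydroxy-4H-chromen-4-one | COc1ccc(-c2cc(=O)c3c(cc(O)c(C/C=C(\C)CCC=C(C)C)c3O)o2)cc1O[Si](C)(C)C(C)(C)C | intermediate
9 | (2S)-2-[3-(tert-butyldimethylsilyloxy)-4-methoxyphenyl]-4,5,7-tris[diethoxy(methyl)silyloxy]-6-geranyl-2H-chromene | COc1ccc([C@@H]2C=C(O[Si](C)(OCC)OCC)c3c(cc(O[Si](C)(OCC)OCC)c(C/C=C(\C)CCC=C(C)C)c3O[Si](C)(OCC)OCC)O2)cc1O[Si](C)(C)C(C)(C)C | intermediate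
10 | (2S)-6-geranyl-5,7-dihydroxy-2-(3-hydroxy-4-methoxyphenyl)chroman-4-one | COc1ccc([C@@H]2CC(=O)c3c(cc(O)c(C/C=C(\C)CCC=C(C)C)c3O)O2)cc1O | target

**Step count**
- Total steps: 4.
- Longest linear sequence: 3 (1 → 3 → 8 → 10, or equally 4 → 6 → 8 → 10).

**Steps most likely to fail**

Step 4 is the riskiest. The silylated flavone may be too electron-rich for hydride transfer, or the enolate may ring-open to a chalcone that is then over-reduced.
- The fallback sets the stereocentre by aryl transfer instead of hydride transfer. It sets out from 3 and comes back at 10.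
- The LiN(SiMe3)2 polyanion of 3 is C-formylated with ethyl formate to 3-(3-geranyl-2,4,6-trihydroxyphenyl)-3-oxopropanal F1.
- F1 closes in warm AcOH to 6-geranyl-5,7-dihydroxy-4H-chromen-4-one F2.
- TBSOTf and 2,6-lutidine give 5,7-bis(tert-butyldimethylsilyloxy)-6-geranyl-4H-chromen-4-one F3.
- Asymmetric 1,4-addition of commercial (3-hydroxy-4-methoxyphenyl)boronic acid, with [RhCl(C2H4)2]2 and (S)-MeO-F12-BIPHEP in toluene/H2O at rt, gives (2S)-5,7-bis(tert-butyldimethylsilyloxy)-6-geranyl-2-(3-hydroxy-4-methoxyphenyl)chroman-4-one F4.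
- Et3N·3HF then gives 10.

Step 3 is the second risk. Ring closure may give too much of the 8-geranyl isomer, or the geranyl chain may suffer in hot AcOH.
- The fallback closes ring C before the geranyl group is present. It sets out from 1 and 6, bypasses 3, and comes back at 8.
- The polyanion of symmetric 1 is acylated with 6 to 1-(2,4,6-trihydroxyphenyl)-3-[3-(tert-butyldimethylsilyloxy)-4-methoxyphenyl]propane-1,3-dione F5.
- The two ortho hydroxyls of F5 are equivalent, so closure gives the single flavone 2-[3-(tert-butyldimethylsilyloxy)-4-methoxyphenyl]-5,7-dihydroxy-4H-chromen-4-one F6.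
- NIS in DMF iodinates the carbon flanked by both free hydroxyls, giving the 6-iodo flavone 2-[3-(tert-butyldimethylsilyloxy)-4-methoxyphenyl]-5,7-dihydroxy-6-iodo-4H-chromen-4-one F7.
- A linear-selective Suzuki–Miyaura coupling with commercial geranylboronic acid pinacol ester (Pd(OAc)2, a bulky dialkylbiaryl phosphine, K3PO4, THF/H2O) gives 8.

Step 1 is the third risk. O-alkylation and geminal double alkylation cap the yield at roughly 40–50%.
- The fallback replaces phenoxide alkylation by halogenation and cross-coupling. It sets out from 1 and comes back at 3.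
- NIS (1.0 equiv, MeCN, 0 °C) gives 3-iodo-2,4,6-trihydroxyacetophenone F8.
- The same linear-selective Suzuki–Miyaura coupling with geranylboronic acid pinacol ester gives 3.

**Further compounds**
F1 | step 4 | 3-(3-geranyl-2,4,6-trihydroxyphenyl)-3-oxopropanal | O=CCC(=O)c1c(O)cc(O)c(C/C=C(\C)CCC=C(C)C)c1O
F2 | step 4 | 6-geranyl-5,7-dihydroxy-4H-chromen-4-one | O=c1ccoc2cc(O)c(C/C=C(\C)CCC=C(C)C)c(O)c12
F3 | step 4 | 5,7-bis(tert-butyldimethylsilyloxy)-6-geranyl-4H-chromen-4-one | O=c1ccoc2cc(O[Si](C)(C)C(C)(C)C)c(C/C=C(\C)CCC=C(C)C)c(O[Si](C)(C)C(C)(C)C)c12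
F4 | step 4 | (2S)-5,7-bis(tert-butyldimethylsilyloxy)-6-geranyl-2-(3-hydroxy-4-methoxyphenyl)chroman-4-one | COc1ccc([C@@H]2CC(=O)c3c(cc(O[Si](C)(C)C(C)(C)C)c(C/C=C(\C)CCC=C(C)C)c3O[Si](C)(C)C(C)(C)C)O2)cc1O
F5 | step 3 | 1-(2,4,6-trihydroxyphenyl)-3-[3-(tert-butyldimethylsilyloxy)-4-methoxyphenyl]propane-1,3-dione | COc1ccc(C(=O)CC(=O)c2c(O)cc(O)cc2O)cc1O[Si](C)(C)C(C)(C)C
F6 | step 3 | 2-[3-(tert-butyldimethylsilyloxy)-4-methoxyphenyl]-5,7-dihydroxy-4H-chromen-4-one | COc1ccc(-c2cc(=O)c3c(O)cc(O)cc3o2)cc1O[Si](C)(C)C(C)(C)C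
F7 | step 3 | 2-[3-(tert-butyldimethylsilyloxy)-4-methoxyphenyl]-5,7-dihydroxy-6-iodo-4H-chromen-4-one | COc1ccc(-c2cc(=O)c3c(cc(O)c(I)c3O)o2)cc1O[Si](C)(C)C(C)(C)C
F8 | step 1 | 3-iodo-2,4,6-trihydroxyacetophenone | CC(=O)c1c(O)cc(O)c(I)c1O
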